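**Retrosynthetic overview**
- Target ⇒ global desilylation of a tetra-TBS flavanone; the C8 prenyl group comes from a C8 allyl group by cross-metathesis (allyl is carried as a Prins-inert stand-in for prenyl).
- Ring C ⇒ asymmetric oxa-Povarov-type [4+2] annulation: an aryl 2-oxadiene oxocarbenium ion (C4a=C8a–O1=C2) plus a terminal ynamide as ketene equivalent forms C2–C3 and C4–C4a; hydrolysis of the enamide gives the C4 ketone.
- Enabling feature: C2 sits between O1 and ring B, whose oxygens at C2' and C4' are ortho and para to it, so an O-aryl O-methyl acetal at C2 ionizes easily. C4a of ring A is ortho to O1 and ortho/para to the oxygens at C5 and C7, and it is the only free ortho carbon because C8 is substituted.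
- Mixed acetal ⇒ ring A phenol (Claisen rearrangement of the allyl ether of bis-silylated phloroglucinol) plus ring B aldehyde dimethyl acetal (Claisen rearrangement of a 4-O-prenyl ether installs the 2-methylbut-3-en-2-yl group).
- Ring order: rings A and B are bought as arenes; ring C is the only ring formed (step 10).

Key step: step 10

Assumption: the sense of induction of the chiral acid in step 10 cannot be predicted with certainty, so the catalyst antipode that gives the (2S) product is selected in a first experiment; both antipodes are accessible. (TBS = tert-butyldimethylsilyl, TBSO = tert-butyldimethylsilyloxy.)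

**Route**

Step 1
Reactants: 1 phloroglucinol
Product: 2 3,5-bis(TBSO)phenol
Conditions: TBSCl (2.0 equiv), imidazole, DMF, 0 °C to rt
Reagents that add atoms: tert-butyldimethylsilyl chloride, CC(C)(C)[Si](C)(C)Cl
Why: Silyl ether formation on a threefold-symmetric triol should give the bis-ether as the main product at two equivalents, separable from mono- and tris-ethers that can be recycled.

Step 2
Reactants: 2 3,5-bis(TBSO)phenol
Product: 3 1-(allyloxy)-3,5-bis(TBSO)benzene
Conditions: allyl alcohol, PPh3, DIAD, THF, 0 °C to rt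
Reagents that add atoms: allyl alcohol, C=CCO
Why: Mitsunobu etherification alkylates the phenol under neutral conditions, so the base-sensitive aryl silyl ethers should neither cleave nor migrate.

Step 3
Reactants: 3 1-(allyloxy)-3,5-bis(TBSO)benzene
Product: 4 2-allyl-3,5-bis(TBSO)phenol
Conditions: N,N-diethylaniline, 190 °C, argon
Reagents that add atoms: none
Why: Aromatic Claisen rearrangement ([3,3] shift, then enolization) should give one product because the two free ortho positions are equivalent.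

Step 4
Reactants: 5 2,4-dihydroxybenzaldehyde
Product: 6 2-hydroxy-4-(3-methylbut-2-en-1-yloxy)benzaldehyde
Conditions: prenyl bromide (1.05 equiv), K2CO3, acetone, 40 °C
Reagents that add atoms: prenyl bromide, CC(C)=CCBr
Why: Williamson etherification should occur at O4 because the 2-hydroxyl is held in a hydrogen bond to the aldehyde and is less nucleophilic.

Step 5
Reactants: 6 2-hydroxy-4-(3-methylbut-2-en-1-yloxy)benzaldehyde
Product: 7 2-(TBSO)-4-(3-methylbut-2-en-1-yloxy)benzaldehyde
Conditions: TBSCl, imidazole, DMF, rt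
Reagents that add atoms: tert-butyldimethylsilyl chloride, CC(C)(C)[Si](C)(C)Cl
Why: Silyl ether formation caps the 2-hydroxyl, which breaks the hydrogen bond that would steer the next rearrangement to C3 and adds bulk next to C3.

Step 6
Reactants: 7 2-(TBSO)-4-(3-methylbut-2-en-1-yloxy)benzaldehyde
Product: 8 2-(TBSO)-4-hydroxy-5-(2-methylbut-3-en-2-yl)benzaldehyde
Conditions: N,N-diethylaniline, 200 °C, sealed tube, argon
Reagents that add atoms: none
Why: Aromatic Claisen rearrangement of an aryl prenyl ether delivers the allyl unit inverted (2-methylbut-3-en-2-yl) to an ortho carbon; the para carbon bears the formyl group, and C5 should be preferred over C3, which is flanked by two oxygen substituents.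

Step 7
Reactants: 8 2-(TBSO)-4-hydroxy-5-(2-methylbut-3-en-2-yl)benzaldehyde
Product: 9 2,4-bis(TBSO)-5-(2-methylbut-3-en-2-yl)benzaldehyde
Conditions: TBSOTf, 2,6-lutidine, CH2Cl2, 0 °C
Reagents that add atoms: tert-butyldimethylsilyl triflate, CC(C)(C)[Si](C)(C)OS(=O)(=O)C(F)(F)F
Why: Silyl ether formation with the reactive triflate should overcome the hindrance of the neighbouring tertiary alkyl group.

Step 8
Reactants: 9 2,4-bis(TBSO)-5-(2-methylbut-3-en-2-yl)benzaldehyde
Product: 10 1-(dimethoxymethyl)-2,4-bis(TBSO)-5-(2-methylbut-3-en-2-yl)benzene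
Conditions: HC(OMe)3, PPTS (cat.), MeOH, rt; Et3N quench
Reagents that add atoms: trimethyl orthoformate, COC(OC)OC
Why: Acetalization driven by the orthoester should convert even this electron-rich aldehyde under acid mild enough for aryl silyl ethers.

Step 9
Reactants: 10 1-(dimethoxymethyl)-2,4-bis(TBSO)-5-(2-methylbut-3-en-2-yl)benzene; 4 2-allyl-3,5-bis(TBSO)phenol
Product: 12 racemic 1-{[2-allyl-3,5-bis(TBSO)phenoxy](methoxy)methyl}-2,4-bis(TBSO)-5-(2-methylbut-3-en-2-yl)benzene, via α-chloro ether 11 (not isolated)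
Conditions: AcCl (1.05 equiv), ZnBr2 (cat.), CH2Cl2, −40 °C; then 4, iPr2NEt, −40 to 0 °C; chromatography on Et3N-deactivated silica
Reagents that add atoms: none
Why: Acetal-to-α-chloro-ether exchange with an acyl chloride followed by O-alkylation of the phenol under amine base (the reaction type used to make aryl alkoxymethyl ethers) should give the mixed acetal, whose racemic acetal carbon is planarized in the next step.

Step 10
Reactants: 12 racemic mixed O-aryl O-methyl acetal; 13 N-ethynyl-N,4-dimethylbenzenesulfonamide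
Product: 17 (S)-8-allyl-5,7-bis(TBSO)-2-[2,4-bis(TBSO)-5-(2-methylbut-3-en-2-yl)phenyl]chroman-4-one, via oxocarbenium ion 14 (not isolated), via keteniminium ion 15 (not isolated), via enamide 16 (not isolated)
Conditions: chiral imidodiphosphorimidate acid HN[P(=NSO2CF3)(O2Ar*)]2 (O2Ar* = 3,3'-bis[3,5-bis(trifluoromethyl)phenyl]-1,1'-binaphthyl-2,2'-diolate; 5 mol%), 13 (3 equiv), 5 Å molecular sieves, toluene, −40 °C; Et3N quench; then 0.5 M HCl, THF, 0 °C
Reagents that add atoms: water, O
Why: Proposed new method: the confined chiral acid protonates the methoxy oxygen of 12, methanol leaves (held by the sieves) and the planar aryl 2-oxadiene oxocarbenium ion 14 (C4a=C8a–O1=C2) forms as a contact ion pair with the chiral anion; the nucleophilic terminal carbon of ynamide 13 adds to C2 (C2–C3 bond), and keteniminium ion 15 is captured at its sp carbon by C4a (C4–C4a bond) before proton loss returns the acid and gives enamide 16, which the acidic work-up hydrolyses to the ketone. The closest known reaction types are the oxa-Povarov reaction of aryl oxocarbenium ions with alkenes under achiral Lewis acids, the Povarov-type annulation of N-arylimines with ynamides, and ion-pair catalysis of oxocarbenium reactions (Prins cyclization, hetero-Diels–Alder reaction) by confined imidodiphosphorimidate acids; new are the O-aryl oxocarbenium/ynamide pairing and its asymmetric control. Ring C, the only ring made, closes by a 6-exo-dig Friedel–Crafts attack on the keteniminium ion (the C=N bond that is broken lies outside the ring), so the whole event is a stepwise polar [4+2] annulation. The one new stereocenter, C2, is set in the first bond formation by the chiral anion, which leaves one face of the ion-paired oxocarbenium ion open; the catalyst antipode is chosen for (2S). Regioselectivity is fixed by the substrate: C8 carries the allyl group, so C4a is the only free carbon ortho to O1, and O1, O5 and O7 all activate it. Chemoselectivity needs the ynamide to outrun other nucleophiles, which is secured by the allyl group standing in for prenyl (a monosubstituted alkene is a much weaker nucleophile than the ynamide, whereas a prenyl group would attack C2 in an intramolecular Prins reaction) and by the bulky silyl ethers that shield C6 and the ring B oxygens.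

Step 11
Reactants: 17 (S)-8-allyl-5,7-bis(TBSO)-2-[2,4-bis(TBSO)-5-(2-methylbut-3-en-2-yl)phenyl]chroman-4-one
Product: 18 (S)-5,7-bis(TBSO)-2-[2,4-bis(TBSO)-5-(2-methylbut-3-en-2-yl)phenyl]-8-(3-methylbut-2-en-1-yl)chroman-4-one
Conditions: second-generation Grubbs catalyst (5 mol%), 2-methyl-2-butene/CH2Cl2 (1:1), 40 °C, sealed tube
Reagents that add atoms: 2-methyl-2-butene, CC=C(C)C
Why: Olefin cross-metathesis should convert the unhindered allyl group to prenyl, while the vinyl group on the quaternary carbon of ring B is too hindered to compete and C2 is untouched under these neutral conditions.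

Step 12
Reactants: 18 (S)-5,7-bis(TBSO)-2-[2,4-bis(TBSO)-5-(2-methylbut-3-en-2-yl)phenyl]-8-(3-methylbut-2-en-1-yl)chroman-4-one
Product: 19 AChE-IN-17, (S)-2-[2,4-dihydroxy-5-(2-methylbut-3-en-2-yl)phenyl]-5,7-dihydroxy-8-(3-methylbut-2-en-1-yl)chroman-4-one
Conditions: HF·pyridine, excess pyridine, THF, 0 °C to rt
Reagents that add atoms: none
Why: Fluoride-mediated desilylation in a pyridine-buffered medium should free all four phenols without the base that opens flavanones by retro-oxa-Michael reaction and without acid strong enough to ionize C2–O1 or cyclize the prenyl group.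

**Compound list**
1 | phloroglucinol | Oc1cc(O)cc(O)c1 | starting material
2 | 3,5-bis(tert-butyldimethylsilyloxy)phenol | Oc1cc(O[Si](C)(C)C(C)(C)C)cc(O[Si](C)(C)C(C)(C)C)c1 | intermediate
3 | 1-(allyloxy)-3,5-bis(tert-butyldimethylsilyloxy)benzene | C=CCOc1cc(O[Si](C)(C)C(C)(C)C)cc(O[Si](C)(C)C(C)(C)C)c1 | intermediate
4 | 2-allyl-3,5-bis(tert-butyldimethylsilyloxy)phenol | C=CCc1c(O)cc(O[Si](C)(C)C(C)(C)C)cc1O[Si](C)(C)C(C)(C)C | intermediate
5 | 2,4-dihydroxybenzaldehyde | O=Cc1ccc(O)cc1O | starting material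
6 | 2-hydroxy-4-(3-methylbut-2-en-1-yloxy)benzaldehyde | O=Cc1ccc(OCC=C(C)C)cc1O | intermediate
7 | 2-(tert-butyldimethylsilyloxy)-4-(3-methylbut-2-en-1-yloxy)benzaldehyde | O=Cc1ccc(OCC=C(C)C)cc1O[Si](C)(C)C(C)(C)C | intermediate
8 | 2-(tert-butyldimethylsilyloxy)-4-hydroxy-5-(2-methylbut-3-en-2-yl)benzaldehyde | O=Cc1cc(C(C)(C)C=C)c(O)cc1O[Si](C)(C)C(C)(C)C | intermediate
9 | 2,4-bis(tert-butyldimethylsilyloxy)-5-(2-methylbut-3-en-2-yl)benzaldehyde | O=Cc1cc(C(C)(C)C=C)c(O[Si](C)(C)C(C)(C)C)cc1O[Si](C)(C)C(C)(C)C | intermediate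
10 | 1-(dimethoxymethyl)-2,4-bis(tert-butyldimethylsilyloxy)-5-(2-methylbut-3-en-2-yl)benzene | COC(OC)c1cc(C(C)(C)C=C)c(O[Si](C)(C)C(C)(C)C)cc1O[Si](C)(C)C(C)(C)C | intermediate
11 | α-chloro ether (racemic, not isolated): 1-[chloro(methoxy)methyl]-2,4-bis(tert-butyldimethylsilyloxy)-5-(2-methylbut-3-en-2-yl)benzene | COC(Cl)c1cc(C(C)(C)C=C)c(O[Si](C)(C)C(C)(C)C)cc1O[Si](C)(C)C(C)(C)C | intermediate
12 | mixed acetal (racemic): 1-{[2-allyl-3,5-bis(tert-butyldimethylsilyloxy)phenoxy](methoxy)methyl}-2,4-bis(tert-butyldimethylsilyloxy)-5-(2-methylbut-3-en-2-yl)benzene | COC(Oc1cc(O[Si](C)(C)C(C)(C)C)cc(O[Si](C)(C)C(C)(C)C)c1CC=C)c1cc(C(C)(C)C=C)c(O[Si](C)(C)C(C)(C)C)cc1O[Si](C)(C)C(C)(C)C | intermediate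
13 | N-ethynyl-N,4-dimethylbenzenesulfonamide | C#CN(C)S(=O)(=O)c1ccc(C)cc1 | starting material
14 | oxocarbenium ion (cation of the ion pair with the catalyst anion, not isolated): [2-allyl-3,5-bis(tert-butyldimethylsilyloxy)phenyl]{[2,4-bis(tert-butyldimethylsilyloxy)-5-(2-methylbut-3-en-2-yl)phenyl]methylidene}oxonium | C=CCc1c([O+]=Cc2cc(C(C)(C)C=C)c(O[Si](C)(C)C(C)(C)C)cc2O[Si](C)(C)C(C)(C)C)cc(O[Si](C)(C)C(C)(C)C)cc1O[Si](C)(C)C(C)(C)C | intermediate
15 | keteniminium ion (not isolated): (S)-N-{3-[2-allyl-3,5-bis(tert-butyldimethylsilyloxy)phenoxy]-3-[2,4-bis(tert-butyldimethylsilyloxy)-5-(2-methylbut-3-en-2-yl)phenyl]prop-1-en-1-ylidene}-N-methyl-4-methylbenzenesulfonamidium | C=CC(C)(C)c1cc([C@@H](Oc2cc(O[Si](C)(C)C(C)(C)C)cc(O[Si](C)(C)C(C)(C)C)c2CC=C)C=C=[N+](C)S(=O)(=O)c2ccc(C)cc2)c(O[Si](C)(C)C(C)(C)C)cc1O[Si](C)(C)C(C)(C)C | intermediate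
16 | enamide (not isolated): (S)-N-{8-allyl-5,7-bis(tert-butyldimethylsilyloxy)-2-[2,4-bis(tert-butyldimethylsilyloxy)-5-(2-methylbut-3-en-2-yl)phenyl]-2H-chromen-4-yl}-N,4-dimethylbenzenesulfonamide | C=CC(C)(C)c1cc([C@@H]2C=C(N(C)S(=O)(=O)c3ccc(C)cc3)c3c(O[Si](C)(C)C(C)(C)C)cc(O[Si](C)(C)C(C)(C)C)c(CC=C)c3O2)c(O[Si](C)(C)C(C)(C)C)cc1O[Si](C)(C)C(C)(C)C | intermediate
17 | (S)-8-allyl-5,7-bis(tert-butyldimethylsilyloxy)-2-[2,4-bis(tert-butyldimethylsilyloxy)-5-(2-methylbut-3-en-2-yl)phenyl]chroman-4-one | C=CC(C)(C)c1cc([C@@H]2CC(=O)c3c(O[Si](C)(C)C(C)(C)C)cc(O[Si](C)(C)C(C)(C)C)c(CC=C)c3O2)c(O[Si](C)(C)C(C)(C)C)cc1O[Si](C)(C)C(C)(C)C | intermediate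
18 | (S)-5,7-bis(tert-butyldimethylsilyloxy)-2-[2,4-bis(tert-butyldimethylsilyloxy)-5-(2-methylbut-3-en-2-yl)phenyl]-8-(3-methylbut-2-en-1-yl)chroman-4-one | C=CC(C)(C)c1cc([C@@H]2CC(=O)c3c(O[Si](C)(C)C(C)(C)C)cc(O[Si](C)(C)C(C)(C)C)c(CC=C(C)C)c3O2)c(O[Si](C)(C)C(C)(C)C)cc1O[Si](C)(C)C(C)(C)C | intermediate
19 | AChE-IN-17, (S)-2-[2,4-dihydroxy-5-(2-methylbut-3-en-2-yl)phenyl]-5,7-dihydroxy-8-(3-methylbut-2-en-1-yl)chroman-4-one | C=CC(C)(C)c1cc([C@@H]2CC(=O)c3c(O)cc(O)c(CC=C(C)C)c3O2)c(O)cc1O | target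

**Step count and risks**

Total step count: 12. Longest linear sequence: 9 steps (steps 4 to 12, from 2,4-dihydroxybenzaldehyde); the ring A branch (steps 1 to 3) joins at step 9.

Steps most likely to fail:

1. Step 10 (Proposed new method). What may go wrong: poor facial discrimination in the ion pair, ionization of the acetal in the wrong direction (loss of the phenol instead of methanol), capture of the keteniminium ion by O1 instead of C4a, or consumption of the ynamide by the acid.
Fallback with known chemistry, setting out from aldehyde 9 and phenol 4 and returning at 17. A catalytic asymmetric Mukaiyama acetate aldol addition of 1-methoxy-1-(trimethylsilyloxy)ethene to 9 (Ti(OiPr)4 with a binaphthol-derived Schiff base ligand, Et2O, 0 °C) should give methyl (R)-3-[2,4-bis(TBSO)-5-(2-methylbut-3-en-2-yl)phenyl]-3-(trimethylsilyloxy)propanoate F1. Mild methanolysis (citric acid, MeOH, 0 °C) frees methyl (R)-3-[2,4-bis(TBSO)-5-(2-methylbut-3-en-2-yl)phenyl]-3-hydroxypropanoate F2. Mitsunobu etherification with 4 (PPh3, DIAD, toluene, 0 °C) forms O1–C2 with inversion and gives methyl (S)-3-[2-allyl-3,5-bis(TBSO)phenoxy]-3-[2,4-bis(TBSO)-5-(2-methylbut-3-en-2-yl)phenyl]propanoate F3. Neutral ester cleavage (Me3SnOH, 1,2-dichloroethane, 70 °C) gives (S)-3-[2-allyl-3,5-bis(TBSO)phenoxy]-3-[2,4-bis(TBSO)-5-(2-methylbut-3-en-2-yl)phenyl]propanoic acid F4. Intramolecular Friedel–Crafts acylation (trifluoroacetic anhydride, CH2Cl2, 0 °C) then closes ring C at C4a to give 17.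

2. Step 9. What may go wrong: Friedel–Crafts C-alkylation of the electron-rich phenol by the ionizing chloro ether instead of O-alkylation, loss of a silyl group from the ionized intermediate to chloride, or re-ionization of the acetal during isolation.
Fallback, setting out from 9 and 4 and returning at 12. NaBH4 (MeOH/THF, 0 °C) reduces 9 to [2,4-bis(TBSO)-5-(2-methylbut-3-en-2-yl)phenyl]methanol F5. Mitsunobu etherification with 4 (PPh3, DIAD, THF) gives 2-allyl-1-{[2,4-bis(TBSO)-5-(2-methylbut-3-en-2-yl)benzyl]oxy}-3,5-bis(TBSO)benzene F6. Oxidative acetalization (DDQ, CH2Cl2/MeOH, 0 °C; hydride abstraction from the electron-rich benzylic ether and capture by methanol) gives 12 without any chloride.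

3. Step 6. What may go wrong: rearrangement to C3 instead of C5, thermal loss of the prenyl group, or onward cyclization of the new phenol onto the new alkene at 200 °C.
Fallback, setting out from 5 and returning at 9 (bypassing 6 to 8). Bromination (Br2, AcOH, rt) gives 5-bromo-2,4-dihydroxybenzaldehyde F7. Silylation (TBSCl, imidazole, DMF) gives 5-bromo-2,4-bis(TBSO)benzaldehyde F8. A Suzuki–Miyaura coupling with prenylboronic acid pinacol ester, under ligand control for bond formation through the γ-carbon of the allyl unit (Pd(OAc)2, a bulky dialkylbiarylphosphine, anhydrous K3PO4, THF, 40 °C), installs the 2-methylbut-3-en-2-yl group and gives 9.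

**Further compounds**
F1 | step 10 | methyl (R)-3-[2,4-bis(tert-butyldimethylsilyloxy)-5-(2-methylbut-3-en-2-yl)phenyl]-3-(trimethylsilyloxy)propanoate | C=CC(C)(C)c1cc([C@H](O[Si](C)(C)C)CC(=O)OC)c(O[Si](C)(C)C(C)(C)C)cc1O[Si](C)(C)C(C)(C)C
F2 | step 10 | methyl (R)-3-[2,4-bis(tert-butyldimethylsilyloxy)-5-(2-methylbut-3-en-2-yl)phenyl]-3-hydroxypropanoate | C=CC(C)(C)c1cc([C@H](O)CC(=O)OC)c(O[Si](C)(C)C(C)(C)C)cc1O[Si](C)(C)C(C)(C)C
F3 | step 10 | methyl (S)-3-[2-allyl-3,5-bis(tert-butyldimethylsilyloxy)phenoxy]-3-[2,4-bis(tert-butyldimethylsilyloxy)-5-(2-methylbut-3-en-2-yl)phenyl]propanoate | C=CC(C)(C)c1cc([C@@H](Oc2cc(O[Si](C)(C)C(C)(C)C)cc(O[Si](C)(C)C(C)(C)C)c2CC=C)CC(=O)OC)c(O[Si](C)(C)C(C)(C)C)cc1O[Si](C)(C)C(C)(C)C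
F4 | step 10 | (S)-3-[2-allyl-3,5-bis(tert-butyldimethylsilyloxy)phenoxy]-3-[2,4-bis(tert-butyldimethylsilyloxy)-5-(2-methylbut-3-en-2-yl)phenyl]propanoic acid | C=CC(C)(C)c1cc([C@@H](Oc2cc(O[Si](C)(C)C(C)(C)C)cc(O[Si](C)(C)C(C)(C)C)c2CC=C)CC(=O)O)c(O[Si](C)(C)C(C)(C)C)cc1O[Si](C)(C)C(C)(C)C
F5 | step 9 | [2,4-bis(tert-butyldimethylsilyloxy)-5-(2-methylbut-3-en-2-yl)phenyl]methanol | OCc1cc(C(C)(C)C=C)c(O[Si](C)(C)C(C)(C)C)cc1O[Si](C)(C)C(C)(C)C
F6 | step 9 | 2-allyl-1-{[2,4-bis(tert-butyldimethylsilyloxy)-5-(2-methylbut-3-en-2-yl)benzyl]oxy}-3,5-bis(tert-butyldimethylsilyloxy)benzene | C=CCc1c(OCc2cc(C(C)(C)C=C)c(O[Si](C)(C)C(C)(C)C)cc2O[Si](C)(C)C(C)(C)C)cc(O[Si](C)(C)C(C)(C)C)cc1O[Si](C)(C)C(C)(C)C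
F7 | step 6 | 5-bromo-2,4-dihydroxybenzaldehyde | O=Cc1cc(Br)c(O)cc1O
F8 | step 6 | 5-bromo-2,4-bis(tert-butyldimethylsilyloxy)benzaldehyde | O=Cc1cc(Br)c(O[Si](C)(C)C(C)(C)C)cc1O[Si](C)(C)C(C)(C)C
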